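## The problem

Elemane numbering is used throughout: the ring is C5–C10; C10 is quaternary and carries methyl C14 and the oxirane C1–C2; C5 carries C4 with its methylene C3 and formyl C15; C7 carries C11 (methylene C13), and C12 closes the lactone to the oxygen on C8; C6 bears the free hydroxyl and C9 the isobutyrate; β is the face of C14.

- The target 30 has one carbocycle, a cyclohexane substituted at every carbon, trans-fused across C7–C8 to an α-methylene-γ-butyrolactone. The acrolein arm on C5 and the oxirane on C10 sit on neighbouring carbons and are trans.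
- There are seven stereocentres: six contiguous ring centres (β: C14, the C4 arm, O6, C11; α: C1, O8, O9) and the exocyclic C1.
- The ring centres can steer one another, because the C5/C10/C6 pattern fixes the ring conformation and so the faces of any ring alkene. C1 lies on a rotating bond next to the quaternary carbon; a Felkin–Anh analysis suggests a carbon nucleophile adding to a C1 aldehyde would favour the wrong epimer, so C1 needs reagent control.
- The fragile groups are two Michael acceptors, a terminal oxirane, and a C6 hydroxyl that can translactonise (12,6 against 12,8) once it is an alkoxide. Whenever C4 is a carbonyl, C5–H is acidic with the C6 oxygen anti-periplanar to it.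
- The enal, the methylene lactone and the oxirane therefore have to appear late, and O6 has to stay protected to the end.
- The enabling feature: C5 and C10 carry trans carbon arms, C6 is oxygenated cis to the C5 arm, and with a temporary β oxygen on C9 the unit C6–C7=C8–C9 is a cis-2-ene-1,4-diol. This is the pattern of a [4+2] adduct of an E,E-1,4-dioxygenated butadiene and an E-trisubstituted dienophile whose two carbonyl carbons become C4 and C1.

## Retrosynthesis

**End game (30 ⇐ 29 ⇐ 27 ⇐ 24).** No skeletal bond is cut. The O6–H bond goes back to a silyl ether (29), the formyl C15 to the methyl of an isopropenyl group (27), and C11=C13 to the saturated lactone 24. Both Michael acceptors and the free hydroxyl are thus made in the last three steps. The forward reactions must be mild: allylic oxidation of CH3 in preference to C5–H, kinetic enolisation of the lactone beside an isobutyrate, and acidic fluoride for the silyl ether.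

**C4 arm (24 ⇐ 23 ⇐ 21 ⇐ 20).** C4=C3 is cut (Wittig on methyl ketone 23), then C4–C15 (methyl addition to aldehyde 21), leaving a primary alcohol 20. An isopropenyl group carried from the start would be shorter. However, OsO4 attacks an exocyclic 1,1-disubstituted alkene before the hindered ring alkene, and the group would not survive the hydrogenolysis and borane steps. C4 is therefore parked as a primary acetate until those steps are over.

**Oxirane (20 ⇐ 18 ⇐ 17 ⇐ 14 ⇐ 13).** The C2–O bond is cut (ring closure of chlorohydrin 18), then C1–H (reduction of chloromethyl ketone 17), then C1–C2 (diazomethane homologation of acid 14, from benzyl ester 13). The alternative, a sulfur ylide on a C1 aldehyde, is one step but relies on substrate control that is predicted to favour the wrong epimer. The chloroketone route sets C1 by a chiral reducing catalyst, and the substrate's own bias for hydride is predicted to be matched. The benzyl ester is chosen as spectator at C10 because it can be removed by hydrogenolysis at a stage that holds no alkene.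

**Lactone and C8/C9 oxygens (13 ⇐ 12 ⇐ 10).** The isobutyryl C–O bond, the O8–C12 bond and the two C–O bonds at C8 and C9 are cut, leading to cyclohexene acid 10. The forward step is a cis-dihydroxylation from the α face, opposite the pseudoaxial C10 methyl and the axial C6 silyloxy group. The equatorial C8 hydroxyl then lactonises; the axial C9 hydroxyl cannot, so the two hydroxyls are differentiated without protection.

**C7–C11 bond (10 ⇐ 7).** The C7–C11 bond is cut by a [3,3] shift back to the C9 allylic acetate 7. The β oxygen on C9 delivers the two-carbon arm to the β face of C7 and moves the alkene to C8=C9, where the α oxygens are wanted. An orthoester rearrangement of a free C9 hydroxyl would first require both acetates to be cleaved and the C6 hydroxyl to be silylated selectively. That selectivity is doubtful (C9–OH is equatorial and neopentylic, C6–OH axial). In the Ireland variant the acetate that the diene brought in is itself the relay.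

**Differentiating the two acetates (7 ⇐ 6 ⇐ 4).** No skeletal bond is cut. In 4 the formyl group is cis and 1,3 to the C6 acetate. Reducing it and letting the acetyl group migrate to the new primary oxygen (6) frees only the C6 hydroxyl, which is then silylated (7). The differentiation rests on the primary-over-secondary ester equilibrium, not on steric discrimination between two hindered secondary alcohols.

**Ring (4 ⇐ 2 + 3).** C5–C6 and C9–C10 are cut. This removes the ring and four stereocentres at once and leads to enal ester 2 and the commercial diene 3. The forward reaction must be endo for the formyl group, face-selective and tolerant of a β,β-disubstituted enal. The symmetric diene removes regiochemistry as an issue.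

**Dienophile (2 ⇐ 1).** The formyl C–O bonds are traced back to the γ-methyl group of benzyl tiglate 1 (allylic oxidation).

## Roads not taken

**Alternative 1:** enzymatic cis-dihydroxylation of an arene.
- Cut: the C8–O and C9–O bonds, traced back to the aromatic ring of 4-iodotoluene A1.
- Forward key step: an arene dioxygenase converts A1 into cis-dihydrodiol A2 as a single enantiomer.
- Merits: the absolute configuration of two carbinol centres comes from the enzyme; the cis-diol is already the C8/C9 pattern; the iodide on the future C7 is a handle for the lactone carbons; the methyl group is already on the future C10.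
- Weak points: C10 must be made quaternary by adding the C1 carbon next to the diol, and C5, C6 and C7 must then be set one at a time on a diene. The two hydroxyls still have to be told apart. A whole-cell fermentation starts the route.
- Comparison: for C8/C9 this road is better than the chosen plan, which relies on an untested asymmetric cycloaddition and a facial dihydroxylation. Against it, the chosen plan sets C5, C6 and C10 in one step and passes C9 on to C7 stereospecifically.

**Alternative 2:** late palladium cyclocarbonylation.
- Cut: O–C12 and C11–C12 of the lactone.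
- Forward key step: alkynol A3 (C8 hydroxyl trans to a C7 ethynyl group) is cyclocarbonylated under palladium catalysis to the α-methylene lactone A4.
- Merits: the methylene lactone is made in one neutral step, with no lactone enolate next to an ester; vinyl and isopropenyl groups are tolerated.
- Weak points: A3 already holds all six ring stereocentres, so the ring, the quaternary centre and the trans ethynyl/hydroxyl pair remain unsolved. The C10 vinyl group leaves the oxirane to a late epoxidation that must compete with two other alkenes and has no control at C1.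
- Comparison: for the lactone itself this road is shorter than the chosen plan (one step against rearrangement, dihydroxylation/lactonisation and methylenation) and avoids strong base. Against it, the chosen plan's three steps also set C7, C8 and C9, and its C1 is set by a catalyst.

**Alternative 3:** acyl radical ring closure from a chiral-pool diol.
- Cut: the C6–C7 bond.
- Forward key step: the acyl radical from selenoester A5 adds 6-exo to the enoate and closes cyclohexanone A6.
- Merits: the C8/C9 diol comes from the chiral pool with secure absolute configuration; the C6 ketone can be reduced to the axial alcohol late; the two-carbon chain on C5 needs only oxidation and α-methylenation to become the enal, which is shorter than the chosen plan's route to that arm.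
- Weak points: C5 and the quaternary C10 must be built by acyclic stereocontrol before the ring exists, which is the hardest part of the molecule. The configuration at C7 depends on the conformation of the cyclising chain. C1 is again a vinyl group. The lactone still needs methylenation.
- Comparison: better for C8/C9 and for the C4 arm. The chosen plan makes the ring and the C5/C6/C10 triad in one catalytic step and carries C1 as a carboxyl group that can be turned into the oxirane under reagent control.

Key step: step 2

## Route

Assumption: the sense of the cycloaddition is assigned from the formyl C–H···O binding model of the boron cation, on which the (S)-catalyst gives 4. If the adduct proves antipodal, the (R)-catalyst is used and nothing else changes.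

Step 1
Reactants: 1 benzyl tiglate
Product: 2 benzyl (E)-2-methyl-4-oxobut-2-enoate
Conditions: SeO2, 1,4-dioxane, 100 °C
Reagents that add atoms: selenium dioxide, O=[Se]=O
Why: Riley oxidation: the ene reaction of SeO2 and the following [2,3]-shift take place at the γ-methyl group (trans to the ester), further oxidation gives the aldehyde, and the E geometry of the enoate is kept.

Step 2
Reactants: 2 benzyl (E)-2-methyl-4-oxobut-2-enoate; 3 (1E,3E)-buta-1,3-diene-1,4-diyl diacetate
Product: 4 benzyl (1S,2S,5R,6S)-2,5-diacetoxy-6-formyl-1-methylcyclohex-3-ene-1-carboxylate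
Conditions: (S)-1-(2-methylphenyl)-3,3-diphenyltetrahydro-1H,3H-pyrrolo[1,2-c][1,3,2]oxazaborole (20 mol%), HN(SO2CF3)2 (16 mol%), 3 (3 equiv), CH2Cl2, −40 → −20 °C
Reagents that add atoms: none
Why: The formyl oxygen of 2 binds to the boron cation of the N-protonated oxazaborolidine (anti to the vinyl group, formyl C–H···O contact to the ring oxygen), which lowers the LUMO of the enal and lays its C=C over one phenyl group; 3 then adds to the open face in a concerted, asynchronous, suprafacial [4+2] cycloaddition, the closest known reaction type being the cationic-oxazaborolidine-catalysed enantioselective Diels–Alder reaction of α,β-unsaturated aldehydes. The cyclohexene is closed by the cycloaddition itself, C9–C10 and C5–C6 forming in the same step. C5 and C10 are set relative to each other by the E geometry of 2 (formyl cis to methyl, trans to the ester), C6 and C9 relative to each other by the E,E geometry of 3 (both acetoxy groups on one face), C6/C9 relative to C5/C10 by the endo position of the coordinated formyl group, and the absolute sense by the catalyst, which shields the rear face. The step needs endo selectivity for the formyl over the ester group and face selectivity; the first follows from the Lewis acid sitting on the more basic aldehyde oxygen, the second from the catalyst, and regiochemistry does not arise because 3 is symmetric. The ester on the same double bond is a second acceptor and should make up for the β,β-disubstitution of the enal.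

Step 3
Reactants: 4 cycloadduct (5β-formyl 6β,9β-diacetate)
Product: 6 benzyl 9β-acetoxy-5β-(acetoxymethyl)-6β-hydroxy-10β-methylcyclohex-7-ene-10α-carboxylate, via hydroxymethyl diacetate 5 (not isolated)
Conditions: NaBH4, EtOH/CH2Cl2, −40 °C; then DBU (0.2 equiv), CH2Cl2, rt
Reagents that add atoms: none
Why: Borohydride reduces only the aldehyde; under mild base the new primary hydroxyl takes over the acetyl group of the cis C6 oxygen through a six-membered orthoacid (1,3-acyl migration), and the equilibrium lies on the side of the primary ester, while the C9 acetate (seven-membered transition state) stays; no stereocentre changes.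

Step 4
Reactants: 6 C6 alcohol
Product: 7 benzyl 9β-acetoxy-5β-(acetoxymethyl)-6β-(tert-butyldimethylsilyloxy)-10β-methylcyclohex-7-ene-10α-carboxylate
Conditions: t-BuMe2SiOSO2CF3, 2,6-lutidine, CH2Cl2, −78 °C
Reagents that add atoms: tert-butyldimethylsilyl trifluoromethanesulfonate, CC(C)(C)[Si](C)(C)OS(=O)(=O)C(F)(F)F
Why: Silylation of the only free hydroxyl with the silyl triflate at −78 °C, where acyl back-migration is frozen.

Step 5
Reactants: 7 silyl ether diacetate
Product: 10 benzyl 5β-(acetoxymethyl)-6β-(tert-butyldimethylsilyloxy)-7β-(carboxymethyl)-10β-methylcyclohex-8-ene-10α-carboxylate, via bis(silyl ketene acetal) 8 (not isolated), via rearranged silyl ester 9 (not isolated)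
Conditions: LiN(iPr)2 (2.6 equiv), Me3SiCl, THF, −78 → 65 °C; then 1 M HCl
Reagents that add atoms: none
Why: Ireland–Claisen rearrangement: both acetates become silyl ketene acetals, but only the C9 one is allylic; its [3,3] shift is suprafacial across the β face, so the configuration of C9–O is handed on to C7 (new stereocentre, acetic acid arm β) while the double bond moves to C8=C9, and the C4 ketene acetal reverts to the acetate on work-up.

Step 6
Reactants: 10 cyclohexene acid
Product: 12 trans-fused 12,8α-lactone with free 9α-hydroxyl (6β-silyloxy, 5β-acetoxymethyl, 10β-methyl, 10α-benzyloxycarbonyl), via diol acid 11 (not isolated)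
Conditions: OsO4 (5 mol%), N-methylmorpholine N-oxide, acetone/H2O, rt; then pyridinium p-toluenesulfonate (cat.), CH2Cl2, rt
Reagents that add atoms: N-methylmorpholine N-oxide, C[N+]1([O-])CCOCC1; water, O (oxygen delivered through catalytic OsO4, O=[Os](=O)(=O)=O)
Why: Upjohn dihydroxylation of the only alkene: in the half-chair with the C5 and C7 arms equatorial, the pseudoaxial C10 methyl and the axial C6 silyloxy group block the β face, so OsO4 should add from the α face and set C8 and C9 (both hydroxyls α); the equatorial C8 hydroxyl then closes the trans-fused γ-lactone with the acid arm on C7, which the axial C9 hydroxyl cannot reach.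

Step 7
Reactants: 12 hydroxy lactone
Product: 13 9α-(2-methylpropanoyl) ester of 12
Conditions: i-PrCOCl, pyridine, 4-(dimethylamino)pyridine, CH2Cl2, 0 → 40 °C
Reagents that add atoms: 2-methylpropanoyl chloride, CC(C)C(Cl)=O
Why: Nucleophile-catalysed acylation of the remaining, hindered axial hydroxyl with an acid chloride; nothing else in 12 is nucleophilic.

Step 8
Reactants: 13 benzyl ester
Product: 14 C10 carboxylic acid
Conditions: H2 (1 atm), Pd/C, EtOAc, rt
Reagents that add atoms: none
Why: Hydrogenolysis of the benzyl ester; at this stage the molecule holds no alkene, and lactone, esters and silyl ether are inert.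

Step 9
Reactants: 14 C10 carboxylic acid
Product: 17 10α-(chloroacetyl) compound, via acid chloride 15 (not isolated), via diazoketone 16 (not isolated)
Conditions: (COCl)2, DMF (cat.), CH2Cl2, 0 °C → rt; CH2N2, Et2O, 0 °C; HCl, Et2O, −20 → 0 °C
Reagents that add atoms: diazomethane, C=[N+]=[N-]; hydrogen chloride, Cl
Why: Acid chloride formation, acylation of diazomethane (first stage of the Arndt–Eistert sequence) and opening of the diazoketone with HCl (Nierenstein reaction) give the chloromethyl ketone; the acyl carbon sits on quaternary C10, so neither ketene formation nor epimerisation is possible.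

Step 10
Reactants: 17 chloromethyl ketone
Product: 18 10α-[(1R)-2-chloro-1-hydroxyethyl] compound
Conditions: (R)-1-methyl-3,3-diphenyltetrahydro-1H,3H-pyrrolo[1,2-c][1,3,2]oxazaborole (0.5 equiv), BH3·SMe2, THF, −20 °C
Reagents that add atoms: none
Why: Corey–Bakshi–Shibata reduction: the tertiary C10 residue is the large and CH2Cl the small group, so the (R)-catalyst delivers hydride to the face that gives the (1R)-alcohol; a Felkin–Anh reading of the substrate (hydride anti to the C10–C5 bond) points the same way, so reagent and substrate should be matched.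

Step 11
Reactants: 18 (1R)-chlorohydrin
Product: 20 10α-[(2R)-oxiran-2-yl] 5β-hydroxymethyl compound, via oxirane acetate 19 (not isolated)
Conditions: K2CO3, MeOH, 0 °C
Reagents that add atoms: none
Why: The carbonate generates the alkoxide, which displaces chloride (3-exo-tet Williamson closure) without touching the C1–O bond, so C1 stays R; the primary acetate is then methanolysed much faster than the hindered axial isobutyrate.

Step 12
Reactants: 20 primary alcohol
Product: 21 5β-formyl compound
Conditions: Dess–Martin periodinane, NaHCO3, CH2Cl2, 0 °C → rt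
Reagents that add atoms: none
Why: Dess–Martin oxidation of the primary alcohol under buffered, non-basic conditions keeps the epimerisable C5 centre and the β-silyloxy group intact.

Step 13
Reactants: 21 aldehyde
Product: 22 5β-(1-hydroxyethyl) compound (both C4 epimers)
Conditions: MeTi(OiPr)3, THF, −40 → 0 °C
Reagents that add atoms: methyltitanium triisopropoxide, C[Ti](OC(C)C)(OC(C)C)OC(C)C
Why: MeTi(OiPr)3 adds to aldehydes far faster than to lactones, esters or oxiranes and is hardly basic; the new carbinol centre at C4 is of no consequence because it is oxidised in the next step.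

Step 14
Reactants: 22 secondary alcohol
Product: 23 5β-acetyl compound
Conditions: Dess–Martin periodinane, NaHCO3, CH2Cl2, 0 °C → rt
Reagents that add atoms: none
Why: Dess–Martin oxidation of the secondary alcohol to the methyl ketone; both C4 epimers converge.

Step 15
Reactants: 23 methyl ketone
Product: 24 5β-(prop-1-en-2-yl) compound
Conditions: Ph3PCH3Br, KN(SiMe3)2, THF, 0 °C → rt
Reagents that add atoms: methylenetriphenylphosphorane, C=P(c1ccccc1)(c1ccccc1)c1ccccc1 (made in the flask from methyltriphenylphosphonium bromide, C[P+](c1ccccc1)(c1ccccc1)c1ccccc1.[Br-])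
Why: Wittig methylenation of the methyl ketone; the unstabilised ylide does not attack lactone, esters or oxirane at this temperature, and the equatorial C5 configuration is the thermodynamically preferred one should the ketone enolise.

Step 16
Reactants: 24 saturated lactone
Product: 27 α-methylene lactone (C11=C13) with 5β-isopropenyl and 6β-silyloxy groups, via Mannich base 25 (not isolated), via trimethylammonium iodide 26 (not isolated)
Conditions: LiN(iPr)2, THF, −78 °C; CH2=NMe2+ I−, −78 → 0 °C; MeI, MeOH, rt; NaHCO3 (aq.), CH2Cl2
Reagents that add atoms: N,N-dimethylmethyleneiminium iodide, C=[N+](C)C.[I-]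
Why: Kinetic deprotonation takes the lactone CH2 (more acidic and less hindered than the isobutyrate CH); Mannich reaction with the iminium salt, N-methylation and base-induced elimination of trimethylamine give the α-methylene lactone.

Step 17
Reactants: 27 isopropenyl compound
Product: 29 6-O-tert-butyldimethylsilyl ether of the target, via allylic alcohol 28 (not isolated)
Conditions: SeO2 (0.5 equiv), t-BuOOH, CH2Cl2, rt; then Dess–Martin periodinane, NaHCO3, CH2Cl2, rt
Reagents that add atoms: tert-butyl hydroperoxide, CC(C)(C)OO (oxygen passed on by SeO2, O=[Se]=O)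
Why: SeO2-catalysed allylic oxidation with t-BuOOH attacks the methyl group of the isopropenyl unit (CH3 before CH; the methylene lactone is too electron-poor for the ene step), and Dess–Martin oxidation brings the allylic alcohol to the enal.

Step 18
Reactants: 29 silyl ether
Product: 30 (3aS,4S,5R,6R,7S,7aR)-4-hydroxy-6-methyl-3-methylidene-6-[(2R)-oxiran-2-yl]-2-oxo-5-(3-oxoprop-1-en-2-yl)octahydro-1-benzofuran-7-yl 2-methylpropanoate
Conditions: HF·pyridine, pyridine, THF, 0 °C → rt
Reagents that add atoms: none
Why: Buffered HF·pyridine cleaves the silyl ether under acidic conditions, under which no alkoxide forms next to the lactone (no translactonisation) and the Michael acceptors are not attacked.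

## Compound list

1 | benzyl tiglate, benzyl (E)-2-methylbut-2-enoate | C/C=C(\C)C(=O)OCc1ccccc1 | starting material
2 | benzyl (E)-2-methyl-4-oxobut-2-enoate | O=C(OCc1ccccc1)/C(C)=C/C=O | intermediate
3 | (1E,3E)-buta-1,3-diene-1,4-diyl diacetate | CC(=O)O/C=C/C=C/OC(C)=O | starting material
4 | benzyl (1S,2S,5R,6S)-2,5-diacetoxy-6-formyl-1-methylcyclohex-3-ene-1-carboxylate (6β,9β-diacetoxy, 5β-formyl, 10β-methyl, 10α-CO2Bn, C7=C8) | CC(=O)O[C@@H]1C=C[C@H](OC(C)=O)[C@@](C)(C(=O)OCc2ccccc2)[C@@H]1C=O | intermediate
5 | 4 with the 5β-formyl group reduced to hydroxymethyl | CC(=O)O[C@@H]1C=C[C@H](OC(C)=O)[C@@](C)(C(=O)OCc2ccccc2)[C@@H]1CO | intermediate (not isolated)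
6 | benzyl 9β-acetoxy-5β-(acetoxymethyl)-6β-hydroxy-10β-methylcyclohex-7-ene-10α-carboxylate | O[C@@H]1C=C[C@H](OC(C)=O)[C@@](C)(C(=O)OCc2ccccc2)[C@@H]1COC(C)=O | intermediate
7 | 6β-O-tert-butyldimethylsilyl ether of 6 | CC(C)(C)[Si](C)(C)O[C@@H]1C=C[C@H](OC(C)=O)[C@@](C)(C(=O)OCc2ccccc2)[C@@H]1COC(C)=O | intermediate
8 | bis(trimethylsilyl ketene acetal) of 7 (both acetyl groups as CH2=C(OSiMe3)–O) | CC(C)(C)[Si](C)(C)O[C@@H]1C=C[C@H](OC(=C)O[Si](C)(C)C)[C@@](C)(C(=O)OCc2ccccc2)[C@@H]1COC(=C)O[Si](C)(C)C | intermediate (not isolated)
9 | trimethylsilyl ester of 10, C4 oxygen still as ketene acetal (7β-CH2CO2SiMe3, C8=C9) | C1=C[C@@H](CC(=O)O[Si](C)(C)C)[C@@H](O[Si](C)(C)C(C)(C)C)[C@@H](COC(=C)O[Si](C)(C)C)[C@]1(C)C(=O)OCc1ccccc1 | intermediate (not isolated)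
10 | benzyl 5β-(acetoxymethyl)-6β-(tert-butyldimethylsilyloxy)-7β-(carboxymethyl)-10β-methylcyclohex-8-ene-10α-carboxylate | C1=C[C@@H](CC(=O)O)[C@@H](O[Si](C)(C)C(C)(C)C)[C@@H](COC(C)=O)[C@]1(C)C(=O)OCc1ccccc1 | intermediate
11 | 8α,9α-dihydroxy derivative of 10 | O[C@@H]1[C@@H](CC(=O)O)[C@@H](O[Si](C)(C)C(C)(C)C)[C@@H](COC(C)=O)[C@](C)(C(=O)OCc2ccccc2)[C@@H]1O | intermediate (not isolated)
12 | trans-fused 12,8α-lactone, 9α-hydroxy, 6β-silyloxy, 5β-acetoxymethyl, 10β-methyl, 10α-CO2Bn | C1C(=O)O[C@@H]2[C@@H]1[C@@H](O[Si](C)(C)C(C)(C)C)[C@@H](COC(C)=O)[C@](C)(C(=O)OCc1ccccc1)[C@@H]2O | intermediate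
13 | 9α-(2-methylpropanoyl) ester of 12 | C1C(=O)O[C@@H]2[C@@H]1[C@@H](O[Si](C)(C)C(C)(C)C)[C@@H](COC(C)=O)[C@](C)(C(=O)OCc1ccccc1)[C@@H]2OC(=O)C(C)C | intermediate
14 | 10α-carboxylic acid from 13 | C1C(=O)O[C@@H]2[C@@H]1[C@@H](O[Si](C)(C)C(C)(C)C)[C@@H](COC(C)=O)[C@](C)(C(=O)O)[C@@H]2OC(=O)C(C)C | intermediate
15 | 10α-carbonyl chloride | C1C(=O)O[C@@H]2[C@@H]1[C@@H](O[Si](C)(C)C(C)(C)C)[C@@H](COC(C)=O)[C@](C)(C(=O)Cl)[C@@H]2OC(=O)C(C)C | intermediate (not isolated)
16 | 10α-(diazoacetyl) compound | C1C(=O)O[C@@H]2[C@@H]1[C@@H](O[Si](C)(C)C(C)(C)C)[C@@H](COC(C)=O)[C@](C)(C(=O)C=[N+]=[N-])[C@@H]2OC(=O)C(C)C | intermediate (not isolated)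
17 | 10α-(chloroacetyl) compound | C1C(=O)O[C@@H]2[C@@H]1[C@@H](O[Si](C)(C)C(C)(C)C)[C@@H](COC(C)=O)[C@](C)(C(=O)CCl)[C@@H]2OC(=O)C(C)C | intermediate
18 | 10α-[(1R)-2-chloro-1-hydroxyethyl] compound | C1C(=O)O[C@@H]2[C@@H]1[C@@H](O[Si](C)(C)C(C)(C)C)[C@@H](COC(C)=O)[C@](C)([C@@H](O)CCl)[C@@H]2OC(=O)C(C)C | intermediate
19 | 10α-[(2R)-oxiran-2-yl] compound, 5β-acetoxymethyl | C1C(=O)O[C@@H]2[C@@H]1[C@@H](O[Si](C)(C)C(C)(C)C)[C@@H](COC(C)=O)[C@](C)([C@@H]1CO1)[C@@H]2OC(=O)C(C)C | intermediate (not isolated)
20 | 10α-[(2R)-oxiran-2-yl] compound, 5β-hydroxymethyl | C1C(=O)O[C@@H]2[C@@H]1[C@@H](O[Si](C)(C)C(C)(C)C)[C@@H](CO)[C@](C)([C@@H]1CO1)[C@@H]2OC(=O)C(C)C | intermediate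
21 | 5β-formyl compound | C1C(=O)O[C@@H]2[C@@H]1[C@@H](O[Si](C)(C)C(C)(C)C)[C@@H](C=O)[C@](C)([C@@H]1CO1)[C@@H]2OC(=O)C(C)C | intermediate
22 | 5β-(1-hydroxyethyl) compound, both C4 epimers | C1C(=O)O[C@@H]2[C@@H]1[C@@H](O[Si](C)(C)C(C)(C)C)[C@@H](C(C)O)[C@](C)([C@@H]1CO1)[C@@H]2OC(=O)C(C)C | intermediate
23 | 5β-acetyl compound | C1C(=O)O[C@@H]2[C@@H]1[C@@H](O[Si](C)(C)C(C)(C)C)[C@@H](C(C)=O)[C@](C)([C@@H]1CO1)[C@@H]2OC(=O)C(C)C | intermediate
24 | 5β-(prop-1-en-2-yl) compound | C1C(=O)O[C@@H]2[C@@H]1[C@@H](O[Si](C)(C)C(C)(C)C)[C@@H](C(C)=C)[C@](C)([C@@H]1CO1)[C@@H]2OC(=O)C(C)C | intermediate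
25 | 11-[(dimethylamino)methyl] lactone, both C11 epimers | CN(C)CC1C(=O)O[C@@H]2[C@@H]1[C@@H](O[Si](C)(C)C(C)(C)C)[C@@H](C(C)=C)[C@](C)([C@@H]1CO1)[C@@H]2OC(=O)C(C)C | intermediate (not isolated)
26 | 11-[(trimethylammonio)methyl] lactone iodide | C[N+](C)(C)CC1C(=O)O[C@@H]2[C@@H]1[C@@H](O[Si](C)(C)C(C)(C)C)[C@@H](C(C)=C)[C@](C)([C@@H]1CO1)[C@@H]2OC(=O)C(C)C.[I-] | intermediate (not isolated)
27 | α-methylene lactone, 5β-isopropenyl, 6β-silyloxy | C=C1C(=O)O[C@@H]2[C@@H]1[C@@H](O[Si](C)(C)C(C)(C)C)[C@@H](C(C)=C)[C@](C)([C@@H]1CO1)[C@@H]2OC(=O)C(C)C | intermediate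
28 | 5β-(3-hydroxyprop-1-en-2-yl) compound | C=C1C(=O)O[C@@H]2[C@@H]1[C@@H](O[Si](C)(C)C(C)(C)C)[C@@H](C(=C)CO)[C@](C)([C@@H]1CO1)[C@@H]2OC(=O)C(C)C | intermediate (not isolated)
29 | 6-O-tert-butyldimethylsilyl ether of the target | C=C1C(=O)O[C@@H]2[C@@H]1[C@@H](O[Si](C)(C)C(C)(C)C)[C@@H](C(=C)C=O)[C@](C)([C@@H]1CO1)[C@@H]2OC(=O)C(C)C | intermediate
30 | (3aS,4S,5R,6R,7S,7aR)-4-hydroxy-6-methyl-3-methylidene-6-[(2R)-oxiran-2-yl]-2-oxo-5-(3-oxoprop-1-en-2-yl)octahydro-1-benzofuran-7-yl 2-methylpropanoate | C=C1C(=O)O[C@@H]2[C@@H]1[C@@H](O)[C@@H](C(=C)C=O)[C@](C)([C@@H]1CO1)[C@@H]2OC(=O)C(C)C | target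

## Step count and least certain steps

Total: 18 steps. Longest linear sequence: 18 steps (1 → 30; diene 3 enters at step 2).

**Step 2 (key step).**
- Risk: slow or unselective cycloaddition. The enal is hindered at the carbon that becomes C10, the diacetoxydiene is a weak diene, and its ester groups can compete for the boron cation, so an uncatalysed background reaction or low face selectivity may result.
- Fallback (from 2, back at 4): 2 is converted with anti-pentane-2,4-diol into the chiral dioxane acetal F1. Under Me3SiOTf catalysis at −78 °C, F1 reacts with 3 as a vinyl-oxocarbenium ion (ionic Diels–Alder reaction), a far stronger dienophile than the neutral enal, and gives acetal F2. The auxiliary now supplies the face bias; the diol enantiomer that leads to the series of 4 is used. Mild aqueous acid then releases 4.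

**Step 5.**
- Risk: the rearrangement needs the C9–O bond pseudoaxial, which pushes the C5 arm towards the β face over which the new bond forms. C-silylation of the acetate enolates or condensation with the neighbouring benzyl ester may then outrun the [3,3] shift.
- Fallback (from 7, back at 12): Tsuji–Trost alkylation of 7 with sodium dimethyl malonate and Pd(PPh3)4. Only the C9 acetate is allylic. Ionisation with inversion and attack of the soft nucleophile anti to palladium at the less hindered terminus C7 give malonate F3, with net retention and the same 1,3-transposition. Krapcho demethoxycarbonylation (LiCl, wet DMSO) gives methyl ester F4. The dihydroxylation of step 6 then gives diol ester F5, which lactonises under the same acid treatment to 12.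

**Step 10.**
- Risk: slow or poorly selective hydride transfer. The ketone is flanked by quaternary C10 and the axial isobutyrate, so uncatalysed borane reduction may compete with the catalysed path.
- Fallback (from 17, back at 19): reduction with NaBH4/CeCl3·7H2O at −78 °C under substrate control gives 18 together with its C1 epimer F6. DBU closes both, to 19 and the (1S)-oxirane F7. Jacobsen hydrolytic kinetic resolution with (R,R)-N,N′-bis(3,5-di-tert-butylsalicylidene)cyclohexane-1,2-diaminocobalt acetate (cobalt in the trivalent state) and a deficit of water hydrolyses F7 to diol F8 and spares 19, which is methanolysed to 20 as in step 11.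

**Step 11.**
- Risk: loss of chemoselectivity in basic methanol: methanolysis of the lactone or the isobutyrate, isobutyryl migration to the C1 alkoxide before ring closure, or attack of the freed C4 alkoxide on the oxirane.
- Fallback (from 18, back at 20, no new compound): closure with DBU in CH2Cl2 gives 19 as an isolated compound. The primary acetate is then hydrolysed with immobilised Candida antarctica lipase B in pH 7 buffer/tert-butyl methyl ether, so that no alkoxide is generated at any point.

**Step 18.**
- Risk: slow cleavage of the hindered axial silyl ether, with opening of the oxirane by fluoride or conjugate addition to the enal during the long exposure.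
- Fallback (from 27, back at 30): the order is changed. HF·pyridine is applied to 27, which has no enal yet, to give alcohol F9. SeO2/t-BuOOH then gives diol F10, and MnO2, which oxidises only the allylic hydroxyl, gives 30.

## Further compounds

F1 | step 2 | benzyl (E)-3-(trans-4,6-dimethyl-1,3-dioxan-2-yl)-2-methylprop-2-enoate (one enantiomer; auxiliary stereochemistry not shown here or in F2) | O=C(OCc1ccccc1)/C(C)=C/C1OC(C)CC(C)O1
F2 | step 2 | trans-4,6-dimethyl-1,3-dioxan-2-yl acetal of 4 | CC(=O)O[C@@H]1C=C[C@H](OC(C)=O)[C@@](C)(C(=O)OCc2ccccc2)[C@@H]1C1OC(C)CC(C)O1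
F3 | step 5 | dimethyl malonate adduct at C7β (C8=C9, 6β-silyloxy, 5β-acetoxymethyl, 10α-CO2Bn) | C1=C[C@@H](C(C(=O)OC)C(=O)OC)[C@@H](O[Si](C)(C)C(C)(C)C)[C@@H](COC(C)=O)[C@]1(C)C(=O)OCc1ccccc1
F4 | step 5 | methyl ester of 10 | C1=C[C@@H](CC(=O)OC)[C@@H](O[Si](C)(C)C(C)(C)C)[C@@H](COC(C)=O)[C@]1(C)C(=O)OCc1ccccc1
F5 | step 5 | 8α,9α-dihydroxy derivative of F4 | O[C@@H]1[C@@H](CC(=O)OC)[C@@H](O[Si](C)(C)C(C)(C)C)[C@@H](COC(C)=O)[C@](C)(C(=O)OCc2ccccc2)[C@@H]1O
F6 | step 10 | C1 epimer of 18, 10α-[(1S)-2-chloro-1-hydroxyethyl] compound | C1C(=O)O[C@@H]2[C@@H]1[C@@H](O[Si](C)(C)C(C)(C)C)[C@@H](COC(C)=O)[C@](C)([C@H](O)CCl)[C@@H]2OC(=O)C(C)C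
F7 | step 10 | C1 epimer of 19, 10α-[(2S)-oxiran-2-yl] compound | C1C(=O)O[C@@H]2[C@@H]1[C@@H](O[Si](C)(C)C(C)(C)C)[C@@H](COC(C)=O)[C@](C)([C@H]1CO1)[C@@H]2OC(=O)C(C)C
F8 | step 10 | 10α-[(1S)-1,2-dihydroxyethyl] compound from hydrolysis of F7 | C1C(=O)O[C@@H]2[C@@H]1[C@@H](O[Si](C)(C)C(C)(C)C)[C@@H](COC(C)=O)[C@](C)([C@H](O)CO)[C@@H]2OC(=O)C(C)C
F0 | step 11 | none | none
F9 | step 18 | 6β-hydroxy compound from desilylation of 27 | C=C1C(=O)O[C@@H]2[C@@H]1[C@@H](O)[C@@H](C(C)=C)[C@](C)([C@@H]1CO1)[C@@H]2OC(=O)C(C)C
F10 | step 18 | 6β-hydroxy 5β-(3-hydroxyprop-1-en-2-yl) compound | C=C1C(=O)O[C@@H]2[C@@H]1[C@@H](O)[C@@H](C(=C)CO)[C@](C)([C@@H]1CO1)[C@@H]2OC(=O)C(C)C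
A1 | alternative 1 | 4-iodotoluene | Cc1ccc(I)cc1
A2 | alternative 1 | (1S,2S)-3-iodo-6-methylcyclohexa-3,5-diene-1,2-diol | CC1=CC=C(I)[C@@H](O)[C@H]1O
A3 | alternative 2 | C8 alcohol with 7β-ethynyl, 6β-silyloxy, 5β-isopropenyl, 10α-vinyl and 9α-(4-methoxybenzyloxy) groups | O[C@@H]1[C@@H](C#C)[C@@H](O[Si](C)(C)C(C)(C)C)[C@@H](C(C)=C)[C@](C)(C=C)[C@@H]1OCc1ccc(OC)cc1
A4 | alternative 2 | trans-fused α-methylene-γ-butyrolactone from A3 | C=C1C(=O)O[C@@H]2[C@@H]1[C@@H](O[Si](C)(C)C(C)(C)C)[C@@H](C(C)=C)[C@](C)(C=C)[C@@H]2OCc1ccc(OC)cc1
A5 | alternative 3 | Se-phenyl selenoester with (E)-enoate and C8/C9 acetonide | O=C([Se]c1ccccc1)[C@@H](CCOCc1ccccc1)[C@](C)(C=C)[C@@H]1OC(C)(C)O[C@@H]1/C=C/C(=O)OC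
A6 | alternative 3 | cyclohexanone (C6 ketone) with C7 acetate arm and C8/C9 acetonide | O=C1[C@H](CC(=O)OC)[C@H]2OC(C)(C)O[C@H]2[C@@](C)(C=C)[C@@H]1CCOCc1ccccc1
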